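The pitfall on this bench is to take the target-forming constant at face value, when it acts on intermediate B and warming pushes intermediate B back towards intermediate A.

    intermediate B → target (k1 = 0.0128 min⁻¹, Ea1 = 79.0 kJ mol⁻¹)
    intermediate A ⇌ intermediate B (K2 = 3.4, k2 = 0.0505 min⁻¹, Ea2 = 82.0 kJ mol⁻¹, ΔH2 = −56.0 kJ mol⁻¹)
    substrate → intermediate A (k3 = 0.0164 min⁻¹, Ea3 = 95.0 kJ mol⁻¹)
    substrate ⇌ intermediate C (K4 = 0.38, k4 = 0.281 min⁻¹, Ea4 = 87.0 kJ mol⁻¹, ΔH4 = −15.0 kJ mol⁻¹)
    substrate → decomposition product (k5 = 2.84 × 10⁻⁵ min⁻¹, Ea5 = 95.0 kJ mol⁻¹)
    (constants at 5 °C)
common to all: substrate 1.1 M; time 25 min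

|  | temperature |
|---|---|
| dusk | 20 °C |
| midnight | 5 °C |
| winter | 35 °C |
- the best flask by amount of target, in percent of the substrate charged; "all alike" if 1.5 percentage points covers them all (dusk / midnight / winter / all alike)
- amount of target at the end, in percent of the substrate charged, dusk
- amount of target at the end, in percent of the substrate charged, midnight
- amount of target at the end, in percent of the substrate charged, winter

To whoever takes over: winter is the flask to watch, and we reckon it in powers of ten. Substrate feeds a pool of intermediate A and intermediate B, and the pool empties through intermediate B. From 5 °C to 35 °C: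

target step: up 1.44 decades, to 0.356 min⁻¹
[intermediate B]/[intermediate A]: moved −1.02 decades, to 0.322, so intermediate B is 24.3% of the pool
pool drain: 0.0867 min⁻¹

In winter the pair relaxes at 6.55 min⁻¹, far faster than that drain, so the pool view holds there. The pool therefore falls tenfold in 26.5 min: this is the decade time, 2.3 over the drain constant.

In winter substrate, shared with intermediate C, enters the pool at 0.744 min⁻¹, a delay of 1.34 min, and the drain is slower than that entry, which makes it the rate-limiting step of this flask. When you arrive, at 25 min, we expect 87.1% target in winter.

Midnight's decade time, reckoned the same way, is 233 min, longer than its run. The target step's activation energy exceeds the size of the enthalpy, and winter's decade time is shorter than midnight's, so we name winter, the hottest flask.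

Don't cool the bath to spare substrate: from midnight to winter decomposition speeds up by a factor of 55 against 28 for the target step, but it shares its activation energy with substrate's productive step, which stays 577 times faster.

The forecast says winter: 85.5% there (range 82% to 88%), 37.5% at dusk and 1.3% at midnight, noting that “the equilibria shift the wrong way on warming but far less than the rates rise”. Our winter figure stands 1.6 percentage points higher.

The flask gives winter: 85.6% in winter, 37.8% at dusk, 1.23% at midnight. Winter's substrate reads 0.00759% at 12.5 min, when its pool holds 40.2%. Reckoned at the decade time of 26.5 min, a further 12.5 min takes that pool to 13.6%. At 25.0 min winter holds 10.9% intermediate A and 3.32% intermediate B, together 14.2%.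

Its constants stand for no real mixture.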